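**Plan**

- Retrosynthesis: cut the C-7 O–acyl ester bond, then the C-5–C-6 bond (ring-closing C-acylation), then the pyran bonds O-2–C-1 and C-4a–C-8a ([3+3] union of an enaminone with pent-3-yn-2-one), then C-7–C-8 (enolate acylation).
- Forward: (R)-lactate dioxolanone → quaternary β-keto lactone → enaminone → aminodienone → in one flask the pyran ring (as a pyrylium ion), then the carbocycle → esterification.
- Enabling feature: the bicycle is the C-acylated anhydrobase of a 4-methylpyrylium ion. Ring oxygen O-2, C-3=C-4 and the exocyclic C-4a=C-5 bond form a dienol ether whose terminus C-5 is nucleophilic. C-6, C-7 and the C-7 oxygen are an α-hydroxy acid unit that can be carried as a 1,3-dioxolan-4-one, which is at once the activated acyl donor and the mask of the tertiary alcohol.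
- Stereochemistry: the only stereocentre, C-7, comes from (R)-lactic acid by self-regeneration of stereocentres (acylation anti to tert-butyl, net retention) and is never enolisable afterwards.

Key step: step 5

Remark: isochromene numbering (C-1, O-2, C-3 … C-8a) is used for the target. C-7 is (R) in the given structure (O > C-8 > C-6 > CH3). The change from (5S) in the dioxolanones to (7R) in 13 is a change of CIP priorities, not an inversion.

**Step 1**
Reactants: 1 (R)-lactic acid; 2 pivalaldehyde
Product: 3 (2R,5R)-2-tert-butyl-5-methyl-1,3-dioxolan-4-one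
Conditions: TsOH·H2O (cat.), H2SO4 (cat.), pentane, reflux, Dean–Stark trap; crystallisation from pentane/Et2O at −78 °C
Reagents that add atoms: pivalaldehyde (2), CC(C)(C)C=O
Why: Acid-catalysed acetalisation of an α-hydroxy acid with azeotropic removal of water should give mainly the cis-dioxolanone, freed from the trans isomer by crystallisation; the lactate centre is untouched and the new acetal centre is the relay for self-regeneration of stereocentres.

**Step 2**
Reactants: 3 (2R,5R)-2-tert-butyl-5-methyl-1,3-dioxolan-4-one; 4 (2E)-3-ethoxyprop-2-enoyl chloride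
Product: 6 (2R,5S)-2-tert-butyl-5-[(2E)-3-ethoxyprop-2-enoyl]-5-methyl-1,3-dioxolan-4-one, via lithium enolate 5 (not isolated)
Conditions: LiN(iPr)2 (commercial solution, 1.05 equiv), THF, −78 °C; then cannulation into 4 (1.3 equiv), THF, −78 °C
Reagents that add atoms: (2E)-3-ethoxyprop-2-enoyl chloride (4), CCO/C=C/C(Cl)=O
Why: Claisen-type C-acylation of a 1,3-dioxolan-4-one lithium enolate with an acid chloride should occur anti to the tert-butyl group, so the acyl group takes the place of the former hydrogen (net retention) and sets the quaternary centre that becomes C-7; inverse addition keeps the enolate away from the β-alkoxy enone product.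

**Step 3**
Reactants: 6 (2R,5S)-2-tert-butyl-5-[(2E)-3-ethoxyprop-2-enoyl]-5-methyl-1,3-dioxolan-4-one; 7 dimethylamine
Product: 8 (2R,5S)-2-tert-butyl-5-[(2E)-3-(dimethylamino)prop-2-enoyl]-5-methyl-1,3-dioxolan-4-one
Conditions: Me2NH (2.0 M in THF, 1.05 equiv), THF, 0 °C
Reagents that add atoms: dimethylamine (7), CNC
Why: Addition–elimination of a secondary amine at the β-carbon of a β-alkoxy enone (enaminone formation) should be far faster at 0 °C than aminolysis of the hindered lactone, and it makes the α-carbon (future C-8a) nucleophilic while keeping the future C-1 at the aldehyde oxidation level.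

**Step 4**
Reactants: 8 (2R,5S)-2-tert-butyl-5-[(2E)-3-(dimethylamino)prop-2-enoyl]-5-methyl-1,3-dioxolan-4-one; 9 pent-3-yn-2-one
Product: 10 (2R,5S)-2-tert-butyl-5-{2-[(dimethylamino)methylidene]-3-methyl-5-oxohex-3-enoyl}-5-methyl-1,3-dioxolan-4-one (mixture of alkene isomers)
Conditions: 9 (1.5 equiv), EtOH, 50 °C
Reagents that add atoms: pent-3-yn-2-one (9), CC#CC(C)=O
Why: Michael addition of the enaminone α-carbon to the β-carbon of the ynone with proton transfer in the protic solvent (first stage of a Bohlmann–Rahtz-type annulation) should give the push–pull 5-aminopenta-2,4-dienone that holds every atom of the pyran ring and the methyl group destined to become C-5; no stereocentre is formed and the alkene geometry equilibrates in the next step.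

**Step 5**
Reactants: 10 (2R,5S)-2-tert-butyl-5-{2-[(dimethylamino)methylidene]-3-methyl-5-oxohex-3-enoyl}-5-methyl-1,3-dioxolan-4-one
Product: 13 (7R)-7-hydroxy-3,7-dimethyl-6H-isochromene-6,8(7H)-dione, via acylpyrylium tetrafluoroborate 11 (not isolated), via methylenepyran anhydrobase 12 (not isolated)
Conditions: HBF4·OEt2 (1.1 equiv), CH2Cl2, −20 → 0 °C; then 2,6-lutidine (3 equiv), MeCN (0.01 M), 0 → 45 °C
Reagents that add atoms: none
Why: Proposed new method: O-protonation of aminodienone 10 triggers the known acid recyclisation of 5-aminopenta-2,4-dienones to pyrylium salts (oxa-6π-electrocyclisation of the 1-oxatriene, then loss of dimethylammonium), which closes the pyran ring as salt 11; 2,6-lutidine, too weak a base to liberate dimethylamine, then removes a proton from the 4-methyl group to give anhydrobase 12, whose exocyclic carbon is the terminus of the dienol ether O–C(Me)=CH–C=CH2. This carbon attacks the dioxolanone carbonyl held five atoms away in a 6-(enolendo)-exo-trig Claisen-type acylation that closes the carbocycle, the tetrahedral intermediate collapses with loss of pivalaldehyde to release the tertiary alkoxide, and proton loss from the now doubly activated CH2 gives the neutral 4-pyranylidene ketone 13. The closest known reactions are the C-acylation of 4-methylpyrylium anhydrobases (4-methylene-4H-pyrans) by acid chlorides or anhydrides and the lateral Claisen acylation of 4-picoline-type anions by esters; new is the intramolecular use of an acylal-type lactone as acyl donor, which should be helped by the six-membered transition state and the irreversible loss of pivalaldehyde. No stereocentre is created: the quaternary centre from step 2 has no α-hydrogen, none of its bonds is broken, and because the formyl-derived carbon already sits on C-8a the two carbonyl arms at C-7 are constitutionally different, so enolisation of the product cannot scramble it. The step needs site selectivity (only the methylene derived from the 4-methyl group can reach the lactone through a six-membered ring; the isomer from the 6-methyl group forms reversibly and returns), absence of nucleophiles at C-1 (the amine stays protonated, the counter-ion is BF4−) and high dilution against anhydrobase–pyrylium coupling.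

**Step 6**
Reactants: 13 (7R)-7-hydroxy-3,7-dimethyl-6H-isochromene-6,8(7H)-dione; 14 (9Z,12Z)-octadeca-9,12-dienoyl chloride
Product: 15 (7R)-3,7-dimethyl-6,8-dioxo-7,8-dihydro-6H-isochromen-7-yl (9Z,12Z)-octadeca-9,12-dienoate
Conditions: 14 (1.5 equiv), Et3N (2 equiv), DMAP (0.2 equiv), CH2Cl2, 0 → 23 °C
Reagents that add atoms: (9Z,12Z)-octadeca-9,12-dienoyl chloride (14), CCCCC/C=C\C/C=C\CCCCCCCC(=O)Cl
Why: DMAP-catalysed esterification of the tertiary α-ketol with the acid chloride, a reaction type well precedented on 7-hydroxy azaphilone cores, should give the target; C-7 cannot epimerise (no α-hydrogen) and the skipped Z,Z-diene is inert under these conditions.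

**Compound list**

1 | (R)-lactic acid | C[C@@H](O)C(=O)O | starting material
2 | pivalaldehyde | CC(C)(C)C=O | starting material
3 | (2R,5R)-2-tert-butyl-5-methyl-1,3-dioxolan-4-one | C[C@H]1O[C@@H](C(C)(C)C)OC1=O | intermediate
4 | (2E)-3-ethoxyprop-2-enoyl chloride | CCO/C=C/C(Cl)=O | starting material
5 | lithium (2R)-2-tert-butyl-5-methyl-2H-1,3-dioxol-4-olate (lithium enolate of 3, not isolated) | CC1=C(O[Li])O[C@H](C(C)(C)C)O1 | intermediate
6 | (2R,5S)-2-tert-butyl-5-[(2E)-3-ethoxyprop-2-enoyl]-5-methyl-1,3-dioxolan-4-one | CCO/C=C/C(=O)[C@]1(C)O[C@@H](C(C)(C)C)OC1=O | intermediate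
7 | dimethylamine | CNC | starting material
8 | (2R,5S)-2-tert-butyl-5-[(2E)-3-(dimethylamino)prop-2-enoyl]-5-methyl-1,3-dioxolan-4-one | CN(C)/C=C/C(=O)[C@]1(C)O[C@@H](C(C)(C)C)OC1=O | intermediate
9 | pent-3-yn-2-one | CC#CC(C)=O | starting material
10 | (2R,5S)-2-tert-butyl-5-{2-[(dimethylamino)methylidene]-3-methyl-5-oxohex-3-enoyl}-5-methyl-1,3-dioxolan-4-one (mixture of alkene isomers) | CN(C)C=C(C(C)=CC(C)=O)C(=O)[C@]1(C)O[C@@H](C(C)(C)C)OC1=O | intermediate
11 | 5-{[(2R,4S)-2-tert-butyl-4-methyl-5-oxo-1,3-dioxolan-4-yl]carbonyl}-2,4-dimethylpyrylium tetrafluoroborate (not isolated) | Cc1cc(C)c(C(=O)[C@]2(C)O[C@@H](C(C)(C)C)OC2=O)c[o+]1.F[B-](F)(F)F | intermediate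
12 | (2R,5S)-2-tert-butyl-5-methyl-5-[(6-methyl-4-methylidene-4H-pyran-3-yl)carbonyl]-1,3-dioxolan-4-one (not isolated) | C=C1C=C(C)OC=C1C(=O)[C@]2(C)O[C@@H](C(C)(C)C)OC2=O | intermediate
13 | (7R)-7-hydroxy-3,7-dimethyl-6H-isochromene-6,8(7H)-dione | O[C@]1(C)C(=O)C=C2C=C(C)OC=C2C1=O | intermediate
14 | (9Z,12Z)-octadeca-9,12-dienoyl chloride (linoleoyl chloride) | CCCCC/C=C\C/C=C\CCCCCCCC(=O)Cl | starting material
15 | (7R)-3,7-dimethyl-6,8-dioxo-7,8-dihydro-6H-isochromen-7-yl (9Z,12Z)-octadeca-9,12-dienoate | CCCCC/C=C\C/C=C\CCCCCCCC(=O)O[C@]1(C)C(=O)C=C2C=C(C)OC=C2C1=O | target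

Total step count: 6. Longest linear sequence: 6 steps (1 → 15).

**Steps most likely to fail**

Risk 1, step 5 (the proposed new method). The anhydrobase may fail to attack the hindered lactone and instead couple with a second pyrylium ion, or ring-opened material may close at carbon to a phenol. The fallback replaces cationic by anionic activation and uses known reaction types; it sets out from 10. HBF4·OEt2 in CH2Cl2, then methanol and 2,6-lutidine at −40 °C, should give the pyrylium pseudobase ether (2R,5S)-2-tert-butyl-5-[(2-methoxy-4,6-dimethyl-2H-pyran-3-yl)carbonyl]-5-methyl-1,3-dioxolan-4-one F1 by addition of the alcohol to the free α-position of the pyrylium ion. LiN(SiMe3)2 in THF at −78 → 0 °C then removes a proton from the 4-methyl group, which is γ to the ketone, and the dienolate is acylated at its γ-carbon by the lactone (vinylogous Dieckmann condensation). Loss of pivalaldehyde and E1cB loss of methoxide from the acetal carbon give 13, where the route is rejoined.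

Risk 2, step 4. The conjugate addition may be slow or misdirected, because the tertiary enaminone is a weak carbon nucleophile and could add to the ynone by a [2+2] addition and ring opening instead. The fallback forms the C-8a–C-4a bond by cross-coupling; it sets out from 8 and 9. Iodination of 8 with N-iodosuccinimide in CH2Cl2 at 0 °C should give (2R,5S)-2-tert-butyl-5-[(2Z)-3-(dimethylamino)-2-iodoprop-2-enoyl]-5-methyl-1,3-dioxolan-4-one F2. Copper-catalysed β-borylation of 9 (CuCl, NaOtBu, Xantphos, bis(pinacolato)diboron, MeOH, THF) should give (3Z)-4-(4,4,5,5-tetramethyl-1,3,2-dioxaborolan-2-yl)pent-3-en-2-one F3. Suzuki–Miyaura coupling of F2 with F3 (PdCl2(dppf), CsF, dioxane, 60 °C, anhydrous to spare the lactone) returns to 10.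

Risk 3, step 2. The hindered enolate may be acylated at oxygen, or may add to the β-alkoxy enone product. The fallback builds the ketone by aldol addition and oxidation; it sets out from 3 (through enolate 5). Addition to acetaldehyde at −78 °C should give (2R,5S)-2-tert-butyl-5-(1-hydroxyethyl)-5-methyl-1,3-dioxolan-4-one F4 as both carbinol epimers, again anti to tert-butyl. Dess–Martin periodinane in CH2Cl2 gives (2R,5S)-5-acetyl-2-tert-butyl-5-methyl-1,3-dioxolan-4-one F5. Condensation of the methyl ketone with N,N-dimethylformamide dimethyl acetal (neat, 80 °C) gives enaminone 8, where the route is rejoined; 6 is bypassed.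

**Further compounds**

F1 | step 5 | (2R,5S)-2-tert-butyl-5-[(2-methoxy-4,6-dimethyl-2H-pyran-3-yl)carbonyl]-5-methyl-1,3-dioxolan-4-one (both epimers at the pyran acetal carbon) | COC1OC(C)=CC(C)=C1C(=O)[C@]2(C)O[C@@H](C(C)(C)C)OC2=O
F2 | step 4 | (2R,5S)-2-tert-butyl-5-[(2Z)-3-(dimethylamino)-2-iodoprop-2-enoyl]-5-methyl-1,3-dioxolan-4-one | CN(C)/C=C(\I)C(=O)[C@]1(C)O[C@@H](C(C)(C)C)OC1=O
F3 | step 4 | (3Z)-4-(4,4,5,5-tetramethyl-1,3,2-dioxaborolan-2-yl)pent-3-en-2-one | CC(=O)/C=C(\C)B1OC(C)(C)C(C)(C)O1
F4 | step 2 | (2R,5S)-2-tert-butyl-5-(1-hydroxyethyl)-5-methyl-1,3-dioxolan-4-one (both carbinol epimers) | CC(O)[C@]1(C)O[C@@H](C(C)(C)C)OC1=O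
F5 | step 2 | (2R,5S)-5-acetyl-2-tert-butyl-5-methyl-1,3-dioxolan-4-one | CC(=O)[C@]1(C)O[C@@H](C(C)(C)C)OC1=O
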